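**Retrosynthetic overview**
1. Chain numbering: C1 = benzylic CH2, C3 and C5 = the acetoxy-bearing carbons, C12 = terminal CH3. The target is the (3R,5S), i.e. syn, diacetate with a free phenol on ring A (the guaiacyl ring).
2. Enabling feature: the single methylene C4 lies between the two oxygen-bearing stereocentres C3 and C5 (the acyclic 1,3-dioxygenated triad C3–C4–C5). If both C–O bonds are read as C–B bonds, C4 is the carbon atom of bis(pinacolatoboryl)methane.
3. Key disconnections: C4–C5, then C3–C4. Both bonds are made in one flask by 1,2-metallate rearrangement of chiral α-lithiated 2,4,6-triisopropylbenzoates on that linchpin, followed by double C–B oxidation in the same flask. The three components are the octyl ester (C5–C12), the linchpin (C4) and the arylpropyl ester (C1–C3 plus ring A).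
4. End game: acetylation of the syn-3,5-diol, then removal of the phenol silyl group.
5. Rings: none is formed. Ring A is bought with dihydroconiferyl alcohol, and the two dioxaborolane rings are temporary and leave in the oxidation.

Key step: step 4

Assumption: s-BuLi/(−)-sparteine is taken to remove the pro-S hydrogen of a primary alkyl 2,4,6-triisopropylbenzoate, and (+)-sparteine the pro-R hydrogen, as is established for this class of α-oxy organolithium reagents.

Step 1
Reactants: 1 1-bromooctane; 2 2,4,6-triisopropylbenzoic acid
Product: 3 octyl 2,4,6-triisopropylbenzoate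
Conditions: K2CO3, DMF, 60 °C
Reagents that add atoms: none
Why: SN2 O-alkylation of the potassium carboxylate by a primary bromide avoids any attack at the hindered acyl carbon, and no stereocentre is involved.

Step 2
Reactants: 4 dihydroconiferyl alcohol [3-(4-hydroxy-3-methoxyphenyl)propan-1-ol]; 2 2,4,6-triisopropylbenzoic acid
Product: 5 3-(4-hydroxy-3-methoxyphenyl)propyl 2,4,6-triisopropylbenzoate
Conditions: PPh3, DIAD, THF, 0 °C → rt
Reagents that add atoms: none
Why: In this Mitsunobu esterification the carboxylic acid, far more acidic than the phenol, protonates the betaine and its carboxylate displaces the primary alkoxyphosphonium ion, so the phenol should stay free (chemoselective Mitsunobu esterification of phenolic alcohols is a known reaction type); no stereocentre is involved.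

Step 3
Reactants: 5 3-(4-hydroxy-3-methoxyphenyl)propyl 2,4,6-triisopropylbenzoate
Product: 6 3-[3-methoxy-4-(triisopropylsilyloxy)phenyl]propyl 2,4,6-triisopropylbenzoate
Conditions: TIPSCl, imidazole, DMF, rt
Reagents that add atoms: chlorotriisopropylsilane (TIPSCl), CC(C)[Si](Cl)(C(C)C)C(C)C
Why: Imidazole-promoted silylation of the only free OH gives a bulky aryl silyl ether that should resist s-BuLi, should not direct ring lithiation and should survive mild perborate oxidation.

Step 4
Reactants: 3 octyl 2,4,6-triisopropylbenzoate; 7 bis(pinacolatoboryl)methane; 6 3-[3-methoxy-4-(triisopropylsilyloxy)phenyl]propyl 2,4,6-triisopropylbenzoate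
Product: 14 (3R,5S)-1-[3-methoxy-4-(triisopropylsilyloxy)phenyl]dodecane-3,5-diol, via lithiated octyl ester 8 (not isolated), via first boronate complex 9 (not isolated), via 1,2-bis(boronate) 10 (not isolated), via lithiated arylpropyl ester 11 (not isolated), via second boronate complex 12 (not isolated), via 1,3-bis(boronate) 13 (not isolated)
Conditions: (a) 3, s-BuLi, (+)-sparteine, Et2O, −78 °C; then 7, −78 → 35 °C; (b) recool to −78 °C, transfer by cannula into 11 [from 6 (slight excess), s-BuLi, (−)-sparteine, Et2O, −78 °C]; −78 → 35 °C; (c) add THF and aq. NaBO3·4H2O, rt; no work-up between (a), (b) and (c)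
Reagents that add atoms: sodium perborate tetrahydrate (NaBO3·4H2O, drawn as its dimeric peroxoborate salt), [Na+].[Na+].O[B-]1(O)OO[B-](O)(O)OO1
Why: Each ester is deprotonated at its OCH2 group by s-BuLi bound to one antipode of sparteine to give a configurationally stable α-oxy organolithium (8, later 11), which adds to tricoordinate boron with retention to give a boronate complex (9, later 12); on warming, the boron-bound CH2 group shifts to the neighbouring carbon antiperiplanar to the leaving carboxylate, with inversion there, so that C4–C5 and then C3–C4 are made, and perborate finally turns both C–B bonds into C–OH with retention. The closest known reaction types are lithiation–borylation (a Matteson-type 1,2-metallate rearrangement) as applied to the one-directional homologation of bis(pinacolatoboryl)methane and to the primary-selective homologation of 1,2-bis(boronic esters), both followed by oxidation to 1,3-diols; running the two stages in one flask follows the practice of iterative homologation without purification. No ring of the target is closed; the dioxaborolane rings are only carried through and leave as pinacol. C5 (S) is set by (+)-sparteine, which directs removal of the pro-R hydrogen of 3, and C3 (R) by (−)-sparteine, which directs removal of the pro-S hydrogen of 6, each followed by the retention–inversion–retention sequence, so both centres are under independent reagent control and the syn pattern simply requires the two antipodes. The step needs mono-addition to 7 (secured by the bulk of diamine-bound 8, which should not build a second, geminal boronate, and by the decay of surplus 8 on warming), attack of 11 at the primary CH2–B and not at the secondary CH–B of 10 (secured by the steric gap between the two boron atoms), and lithiation at OCH2 rather than on ring A or at C1 (secured by carbonyl-directed deprotonation and by the bulky, non-directing OSi(i-Pr)3 group). Because two enantioenriched partners are joined, the minor lithiation pathways should end mainly in the anti diol, which chromatography should remove, so 14 should be obtained as essentially one enantiomer.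

Step 5
Reactants: 14 (3R,5S)-1-[3-methoxy-4-(triisopropylsilyloxy)phenyl]dodecane-3,5-diol
Product: 15 (3R,5S)-1-[3-methoxy-4-(triisopropylsilyloxy)phenyl]dodecane-3,5-diyl diacetate
Conditions: Ac2O, pyridine, DMAP (cat.), CH2Cl2, rt
Reagents that add atoms: acetic anhydride, CC(=O)OC(C)=O
Why: DMAP-catalysed O-acylation esterifies both secondary alcohols without touching either C–O bond, so C3 and C5 keep their configuration and the silyl ether is inert.

Step 6
Reactants: 15 (3R,5S)-1-[3-methoxy-4-(triisopropylsilyloxy)phenyl]dodecane-3,5-diyl diacetate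
Product: 16 (3R,5S)-1-(4-hydroxy-3-methoxyphenyl)dodecane-3,5-diyl diacetate (target)
Conditions: Bu4NF, AcOH (1:1), THF, 0 °C
Reagents that add atoms: none
Why: Fluoride-driven cleavage of the aryl Si–O bond is fast, and the acetic acid buffer protonates the phenoxide at once, so acetyl transfer or acetate loss should not occur and the stereocentres are untouched.

**Compound list**
1 | 1-bromooctane | CCCCCCCCBr | starting material
2 | 2,4,6-triisopropylbenzoic acid | CC(C)c1cc(C(C)C)c(C(=O)O)c(C(C)C)c1 | starting material
3 | octyl 2,4,6-triisopropylbenzoate | CCCCCCCCOC(=O)c1c(C(C)C)cc(C(C)C)cc1C(C)C | intermediate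
4 | dihydroconiferyl alcohol, 3-(4-hydroxy-3-methoxyphenyl)propan-1-ol | COc1cc(CCCO)ccc1O | starting material
5 | 3-(4-hydroxy-3-methoxyphenyl)propyl 2,4,6-triisopropylbenzoate | COc1cc(CCCOC(=O)c2c(C(C)C)cc(C(C)C)cc2C(C)C)ccc1O | intermediate
6 | 3-[3-methoxy-4-(triisopropylsilyloxy)phenyl]propyl 2,4,6-triisopropylbenzoate | COc1cc(CCCOC(=O)c2c(C(C)C)cc(C(C)C)cc2C(C)C)ccc1O[Si](C(C)C)(C(C)C)C(C)C | intermediate
7 | bis(pinacolatoboryl)methane, bis(4,4,5,5-tetramethyl-1,3,2-dioxaborolan-2-yl)methane | CC1(C)OB(CB2OC(C)(C)C(C)(C)O2)OC1(C)C | starting material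
8 | (R)-1-lithiooctyl 2,4,6-triisopropylbenzoate, present as its (+)-sparteine complex (ligand not drawn) | [Li][C@H](CCCCCCC)OC(=O)c1c(C(C)C)cc(C(C)C)cc1C(C)C | intermediate
9 | lithium boronate complex of 8 with one boron of 7, (R) at the O-bearing carbon | [Li+].CCCCCCC[C@H](OC(=O)c1c(C(C)C)cc(C(C)C)cc1C(C)C)[B-]1(CB2OC(C)(C)C(C)(C)O2)OC(C)(C)C(C)(C)O1 | intermediate
10 | (R)-2,2'-(nonane-1,2-diyl)bis(4,4,5,5-tetramethyl-1,3,2-dioxaborolane) | CCCCCCC[C@@H](CB1OC(C)(C)C(C)(C)O1)B1OC(C)(C)C(C)(C)O1 | intermediate
11 | (S)-1-lithio-3-[3-methoxy-4-(triisopropylsilyloxy)phenyl]propyl 2,4,6-triisopropylbenzoate, present as its (−)-sparteine complex (ligand not drawn) | [Li][C@@H](CCc1ccc(O[Si](C(C)C)(C(C)C)C(C)C)c(OC)c1)OC(=O)c1c(C(C)C)cc(C(C)C)cc1C(C)C | intermediate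
12 | lithium boronate complex of 11 with the primary boron of 10, (S) at the O-bearing carbon, (R) at the CH–B carbon | [Li+].CCCCCCC[C@@H](C[B-]1(OC(C)(C)C(C)(C)O1)[C@@H](CCc1ccc(O[Si](C(C)C)(C(C)C)C(C)C)c(OC)c1)OC(=O)c1c(C(C)C)cc(C(C)C)cc1C(C)C)B1OC(C)(C)C(C)(C)O1 | intermediate
13 | 2,2'-{(3R,5S)-1-[3-methoxy-4-(triisopropylsilyloxy)phenyl]dodecane-3,5-diyl}bis(4,4,5,5-tetramethyl-1,3,2-dioxaborolane) | CCCCCCC[C@@H](C[C@@H](CCc1ccc(O[Si](C(C)C)(C(C)C)C(C)C)c(OC)c1)B1OC(C)(C)C(C)(C)O1)B1OC(C)(C)C(C)(C)O1 | intermediate
14 | (3R,5S)-1-[3-methoxy-4-(triisopropylsilyloxy)phenyl]dodecane-3,5-diol (syn) | CCCCCCC[C@@H](C[C@@H](CCc1ccc(O[Si](C(C)C)(C(C)C)C(C)C)c(OC)c1)O)O | intermediate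
15 | (3R,5S)-1-[3-methoxy-4-(triisopropylsilyloxy)phenyl]dodecane-3,5-diyl diacetate | CCCCCCC[C@@H](C[C@@H](CCc1ccc(O[Si](C(C)C)(C(C)C)C(C)C)c(OC)c1)OC(C)=O)OC(C)=O | intermediate
16 | (3R,5S)-1-(4-hydroxy-3-methoxyphenyl)dodecane-3,5-diyl diacetate | CCCCCCC[C@@H](C[C@@H](CCc1ccc(O)c(OC)c1)OC(C)=O)OC(C)=O | target

**Total step count:** 6.
**Longest linear sequence:** 5 (steps 2, 3, 4, 5, 6, from 4 to 16).

**Steps most likely to fail**

Step 4.
- What may go wrong: in the single flask, carry-over of unconsumed 7, lithium carboxylate and free diamine from the first stage may divert 11. The bulky diamine-bound 11 may also add sluggishly to the β-branched primary boron of 10. Some surplus 8 may survive long enough to homologate 10 a second time.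
- Fallback: it sets out from 6 and comes back to the route at 14. The one-flask linchpin plan is given up for a stepwise union of two purified fragments, in which C5 is set by catalysis instead of by a carbenoid.
- Commercial 1-nonene is diborated enantioselectively with B2pin2 (Pt(dba)3, TADDOL-derived phenylphosphonite ligand, antipode chosen to give the R product, THF, 60 °C), and 10 is isolated pure.
- In parallel, 6 is lithiated with s-BuLi/(−)-sparteine and trapped with Me3SnCl with retention. This gives (S)-3-[3-methoxy-4-(triisopropylsilyloxy)phenyl]-1-(trimethylstannyl)propyl 2,4,6-triisopropylbenzoate F1, which can be purified.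
- Tin–lithium exchange (n-BuLi, Et2O, −78 °C) regenerates 11 free of diamine, hence smaller. It is added to pure 10, and 12, 13 and, after oxidation, 14 follow as before.

Step 2.
- What may go wrong: competing alkylation of the free phenol oxygen by the alkoxyphosphonium ion, leading to ether formation and oligomerisation.
- Fallback: it sets out from 4 and comes back at 6, bypassing 5. The two OH groups are told apart by acidity before any ester is made.
- One equivalent of NaH (THF, 0 °C) turns only the phenol of 4 into its sodium salt, which is silylated with TIPSCl to give 3-[3-methoxy-4-(triisopropylsilyloxy)phenyl]propan-1-ol F2.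
- Mitsunobu esterification of F2 with 2 (PPh3, DIAD), now with no phenol present, gives 6.

Step 6.
- What may go wrong: acetyl transfer to the liberated phenoxide, or partial loss of a secondary acetate under fluoride.
- Fallback: it sets out from 14 and comes back at 16. The silyl group is removed before any acetate is present, and the phenol is freed at the end by ester chemoselectivity instead.
- Bu4NF (THF) converts 14 into (3R,5S)-1-(4-hydroxy-3-methoxyphenyl)dodecane-3,5-diol F3.
- Ac2O/pyridine/DMAP gives the triacetate (3R,5S)-1-(4-acetoxy-3-methoxyphenyl)dodecane-3,5-diyl diacetate F4.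
- One equivalent of pyrrolidine (CH2Cl2, 0 °C) cleaves only the aryl acetate by aminolysis, because phenoxide is by far the better leaving group. This gives 16.

Further compounds
F1 | step 4 | (S)-3-[3-methoxy-4-(triisopropylsilyloxy)phenyl]-1-(trimethylstannyl)propyl 2,4,6-triisopropylbenzoate | C[Sn](C)(C)[C@@H](CCc1ccc(O[Si](C(C)C)(C(C)C)C(C)C)c(OC)c1)OC(=O)c1c(C(C)C)cc(C(C)C)cc1C(C)C
F2 | step 2 | 3-[3-methoxy-4-(triisopropylsilyloxy)phenyl]propan-1-ol | COc1cc(CCCO)ccc1O[Si](C(C)C)(C(C)C)C(C)C
F3 | step 6 | (3R,5S)-1-(4-hydroxy-3-methoxyphenyl)dodecane-3,5-diol | CCCCCCC[C@@H](C[C@@H](CCc1ccc(O)c(OC)c1)O)O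
F4 | step 6 | (3R,5S)-1-(4-acetoxy-3-methoxyphenyl)dodecane-3,5-diyl diacetate | CCCCCCC[C@@H](C[C@@H](CCc1ccc(OC(C)=O)c(OC)c1)OC(C)=O)OC(C)=O
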